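**Plan**

- Retrosynthesis: the last cut removes both isopropylidene caps together, C2'''=C3''' of the C6 side chain on ring A and C6''=C7'' of the C3 side chain, leaving a bis-vinyl flavone and 2-methylbut-2-ene. Before that, the C6–C1''' bond is traced back to an O5 allyl ether, ring C is opened at O1–C2 and C3–C4 to a symmetrical salicylaldehyde and an aryl alkyl alkyne, and the alkyne–C1'' bond is cut to a terminal epoxide.
- Forward order: chain epoxide from hex-5-en-2-one, union with the ring B acetylene, acetonide, rhodium-catalysed annulation that closes ring C (rings A and B arrive preformed), O5 allylation and Claisen shift to C6, removal of all acetals, twofold cross metathesis.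
- Stereochemistry: Sharpless epoxidation with L-(+)-diethyl tartrate sets C2'' (S); acid hydrolysis with inversion at the tertiary epoxide carbon sets C3'' (R); no later step breaks a bond at either centre.
- Enabling feature: the C2'''=C3''' alkene lies between the C5 and C7 hydroxyls of ring A and the C6''=C7'' alkene within ring-closing distance of the C3'' hydroxyl, yet both are the same Me2C=CH terminus. Both can therefore pass through the acidic deprotection as inert vinyl groups and be capped in one operation.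

Key step: step 15

Remark: the C3 side chain is numbered C1''–C7'' outward from the chromenone and the C6 group C1'''–C3'''; the minor Z ester of step 1 is assumed to be separable on silica.

**Route**

Step 1
Reactants: 1 hex-5-en-2-one
Product: 2 ethyl (2E)-3-methylhepta-2,6-dienoate
Conditions: (EtO)2P(O)CH2CO2Et, NaH, THF, 0 °C to reflux; chromatography removes the Z ester
Reagents that add atoms: triethyl phosphonoacetate, CCOC(=O)CP(=O)(OCC)OCC
Why: Horner–Wadsworth–Emmons olefination of a methyl ketone with a stabilised phosphonate should favour the E trisubstituted enoate, and the geometric isomers are separable.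

Step 2
Reactants: 2 ethyl (2E)-3-methylhepta-2,6-dienoate
Product: 3 (2E)-3-methylhepta-2,6-dien-1-ol
Conditions: i-Bu2AlH (2.2 equiv), CH2Cl2, −78 to 0 °C; Rochelle salt work-up
Reagents that add atoms: none
Why: 1,2-reduction of the conjugated ester by the aluminium hydride gives the allylic alcohol and leaves both alkenes and the E geometry untouched.

Step 3
Reactants: 3 (2E)-3-methylhepta-2,6-dien-1-ol
Product: 4 [(2S,3S)-3-(but-3-en-1-yl)-3-methyloxiran-2-yl]methanol
Conditions: Ti(Oi-Pr)4 (10 mol %), L-(+)-diethyl tartrate (12 mol %), t-BuOOH, 4 Å molecular sieves, CH2Cl2, −20 °C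
Reagents that add atoms: tert-butyl hydroperoxide, CC(C)(C)OO
Why: Sharpless asymmetric epoxidation, in which the titanium tartrate complex bound to the allylic hydroxyl delivers oxygen to one alkene face (L-(+)-tartrate giving the 2S,3S epoxide), while the remote terminal alkene has no directing group and stays inert.

Step 4
Reactants: 4 [(2S,3S)-3-(but-3-en-1-yl)-3-methyloxiran-2-yl]methanol
Product: 5 (2S,3R)-3-methylhept-6-ene-1,2,3-triol
Conditions: HClO4 (5 mol %), THF–H2O (3:1), 0 °C to rt
Reagents that add atoms: water, O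
Why: Acid-catalysed epoxide hydrolysis, in which water attacks the protonated epoxide from the rear at the tertiary carbon C3 (inversion, giving 3R), while C2 keeps its configuration because its C–O bond is not broken and attack there is disfavoured by the adjacent hydroxymethyl group.

Step 5
Reactants: 5 (2S,3R)-3-methylhept-6-ene-1,2,3-triol
Product: 7 (2R)-2-[(2S)-oxiran-2-yl]hex-5-en-2-ol, via primary tosylate 6 (not isolated)
Conditions: TsCl (1.05 equiv), Et3N, Bu2SnO (2 mol %), CH2Cl2, 0 °C; then K2CO3, MeOH, 0 °C, short contact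
Reagents that add atoms: none
Why: Tin-mediated sulfonylation picks the primary hydroxyl of the 1,2-diol and the secondary alkoxide then closes the terminal epoxide by intramolecular Williamson displacement at C1, so no bond to either stereocentre is broken.

Step 6
Reactants: 8 2,4-dihydroxybenzaldehyde
Product: 9 2,4-bis(methoxymethoxy)benzaldehyde
Conditions: NaH, MOMCl (2.5 equiv), DMF, 0 °C to rt
Reagents that add atoms: chloromethyl methyl ether, COCCl
Why: Williamson-type O-alkylation of both phenoxides, the sodium salt in DMF overcoming the hydrogen bond of the ortho hydroxyl to the formyl group.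

Step 7
Reactants: 9 2,4-bis(methoxymethoxy)benzaldehyde
Product: 10 1-ethynyl-2,4-bis(methoxymethoxy)benzene
Conditions: dimethyl (1-diazo-2-oxopropyl)phosphonate, K2CO3, MeOH, rt
Reagents that add atoms: dimethyl (1-diazo-2-oxopropyl)phosphonate, COP(=O)(OC)C(=[N+]=[N-])C(C)=O
Why: Ohira–Bestmann homologation turns the aldehyde into the terminal alkyne under carbonate conditions that the acetal ethers tolerate.

Step 8
Reactants: 7 (2R)-2-[(2S)-oxiran-2-yl]hex-5-en-2-ol, 10 1-ethynyl-2,4-bis(methoxymethoxy)benzene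
Product: 11 (4S,5R)-1-[2,4-bis(methoxymethoxy)phenyl]-5-methylnon-8-en-1-yne-4,5-diol
Conditions: 10 (2.5 equiv), n-BuLi, THF, −78 °C; BF3·OEt2; then 7, −78 °C; NH4Cl quench
Reagents that add atoms: none
Why: BF3-promoted opening of a terminal epoxide by a lithium acetylide takes place at the unsubstituted carbon, so the stereocentres are not involved, and the surplus acetylide absorbs the tertiary hydroxyl proton and is recovered as 10.

Step 9
Reactants: 11 alkyne diol
Product: 12 (4S,5R)-4-{3-[2,4-bis(methoxymethoxy)phenyl]prop-2-yn-1-yl}-5-(but-3-en-1-yl)-2,2,5-trimethyl-1,3-dioxolane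
Conditions: 2,2-dimethoxypropane, PPTS (10 mol %), CH2Cl2, rt
Reagents that add atoms: 2,2-dimethoxypropane, COC(C)(C)OC
Why: Acid-catalysed transketalisation ties the vicinal diol into a dioxolane and so masks the homopropargylic hydroxyl before the metal-catalysed annulation.

Step 10
Reactants: 13 2,4,6-trihydroxybenzaldehyde
Product: 14 2,6-dihydroxy-4-(methoxymethoxy)benzaldehyde
Conditions: MOMCl (1.05 equiv), i-Pr2NEt (1.1 equiv), THF, 0 °C
Reagents that add atoms: chloromethyl methyl ether, COCCl
Why: Selective O-alkylation, since the para hydroxyl is the most acidic and the only one not hydrogen-bonded to the formyl group, so one equivalent of electrophile should go there.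

Step 11
Reactants: 12 alkyne acetonide, 14 2,6-dihydroxy-4-(methoxymethoxy)benzaldehyde
Product: 15 3-{[(4S,5R)-5-(but-3-en-1-yl)-2,2,5-trimethyl-1,3-dioxolan-4-yl]methyl}-2-[2,4-bis(methoxymethoxy)phenyl]-5-hydroxy-7-(methoxymethoxy)-4H-chromen-4-one
Conditions: [RhCl(cod)]2 (2.5 mol %), C5H2Ph4 (10 mol %), Cu(OAc)2 (2.1 equiv), o-xylene, 130 °C, N2
Reagents that add atoms: none
Why: Rhodium-catalysed oxidative annulation of a salicylaldehyde with an internal alkyne, in which phenoxide-directed cleavage of the formyl C–H bond at trivalent rhodium, alkyne insertion with the aryl-bearing carbon next to the metal and C–O reductive elimination should give the 2-aryl-3-alkyl chromenone, copper diacetate reoxidising monovalent rhodium, and the symmetry of 14 making both hydroxyls equivalent so that the unused one becomes the chelated 5-hydroxyl.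

Step 12
Reactants: 15 5-hydroxyflavone acetonide, 16 allyl bromide
Product: 17 3-{[(4S,5R)-5-(but-3-en-1-yl)-2,2,5-trimethyl-1,3-dioxolan-4-yl]methyl}-2-[2,4-bis(methoxymethoxy)phenyl]-7-(methoxymethoxy)-5-(prop-2-en-1-yloxy)-4H-chromen-4-one
Conditions: K2CO3, DMF, 50 °C
Reagents that add atoms: none
Why: Williamson etherification of the only free hydroxyl, the chelated 5-OH, which needs the polar solvent and gentle heating.

Step 13
Reactants: 17 5-allyloxyflavone acetonide
Product: 18 3-{[(4S,5R)-5-(but-3-en-1-yl)-2,2,5-trimethyl-1,3-dioxolan-4-yl]methyl}-2-[2,4-bis(methoxymethoxy)phenyl]-5-hydroxy-7-(methoxymethoxy)-6-(prop-2-en-1-yl)-4H-chromen-4-one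
Conditions: PhNEt2, 195 °C, sealed tube, Ar
Reagents that add atoms: none
Why: Aromatic Claisen rearrangement, in which the [3,3] shift from O5 can end only at C6, the one free ortho position, and tautomerisation restores the chelated 5-hydroxyl, the basic solvent sparing the acetals.

Step 14
Reactants: 18 6-allyl-5-hydroxyflavone acetonide
Product: 19 2-(2,4-dihydroxyphenyl)-3-[(2S,3R)-2,3-dihydroxy-3-methylhept-6-en-1-yl]-5,7-dihydroxy-6-(prop-2-en-1-yl)-4H-chromen-4-one
Conditions: 3 M aqueous HCl–MeOH (1:4), 45 °C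
Reagents that add atoms: none
Why: Acid-catalysed acetal cleavage removes the three methoxymethyl ethers and the acetonide together, and the monosubstituted allyl and butenyl alkenes are not protonated under these conditions, whereas prenyl-type alkenes would cyclise onto the neighbouring hydroxyls.

Step 15
Reactants: 19 bis-vinyl flavone, 20 2-methylbut-2-ene
Product: 21 2-(2,4-dihydroxyphenyl)-3-[(2S,3R)-2,3-dihydroxy-3,7-dimethyloct-6-en-1-yl]-5,7-dihydroxy-6-(3-methylbut-2-en-1-yl)-4H-chromen-4-one
Conditions: 20 (large excess), RuCl2(=CH-C6H4-2-Oi-Pr)(1,3-dimesitylimidazolidin-2-ylidene) (second-generation Hoveyda–Grubbs catalyst, 2 × 5 mol %), 1,4-benzoquinone (10 mol %), CH2Cl2–EtOAc, 40 °C, sealed tube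
Reagents that add atoms: none
Why: Olefin cross metathesis, in which the ruthenium alkylidene adds to each monosubstituted alkene in a [2+2] sense, cycloreversion expels the terminal CH2 as propene, and the isopropylidene half of 2-methylbut-2-ene is taken up to form the C2'''=C3''' and C6''=C7'' bonds. The closest known reaction is the conversion of allyl arenes and terminal alkenes into prenyl-type alkenes with 2-methylbut-2-ene, which is known to tolerate free phenols and alcohols. No ring is closed and no stereocentre is created, and C2'' and C3'' lie away from the reacting carbons and keep their configuration. The step needs reaction at both terminal alkenes without homodimerisation, which the large excess of the trisubstituted partner secures, and without re-entry of the products, which their trisubstitution secures. It also needs the C6 allyl double bond to stay out of conjugation with ring A, which the fast turnover of an unhindered terminal alkene and the benzoquinone as hydride scavenger should ensure.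

**Compound list**

1 | hex-5-en-2-one | C=CCCC(C)=O | starting material
2 | ethyl (2E)-3-methylhepta-2,6-dienoate | CCOC(=O)/C=C(\C)CCC=C | intermediate
3 | (2E)-3-methylhepta-2,6-dien-1-ol | OC/C=C(\C)CCC=C | intermediate
4 | [(2S,3S)-3-(but-3-en-1-yl)-3-methyloxiran-2-yl]methanol | C=CCC[C@]1(C)O[C@H]1CO | intermediate
5 | (2S,3R)-3-methylhept-6-ene-1,2,3-triol | C=CCC[C@@](C)(O)[C@@H](O)CO | intermediate
6 | (2S,3R)-2,3-dihydroxy-3-methylhept-6-en-1-yl 4-methylbenzenesulfonate (primary tosylate) | C=CCC[C@@](C)(O)[C@@H](O)COS(=O)(=O)c1ccc(C)cc1 | intermediate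
7 | (2R)-2-[(2S)-oxiran-2-yl]hex-5-en-2-ol | C=CCC[C@@](C)(O)[C@@H]1CO1 | intermediate
8 | 2,4-dihydroxybenzaldehyde | O=Cc1ccc(O)cc1O | starting material
9 | 2,4-bis(methoxymethoxy)benzaldehyde | O=Cc1ccc(OCOC)cc1OCOC | intermediate
10 | 1-ethynyl-2,4-bis(methoxymethoxy)benzene | C#Cc1ccc(OCOC)cc1OCOC | intermediate
11 | (4S,5R)-1-[2,4-bis(methoxymethoxy)phenyl]-5-methylnon-8-en-1-yne-4,5-diol | C=CCC[C@@](C)(O)[C@@H](O)CC#Cc1ccc(OCOC)cc1OCOC | intermediate
12 | (4S,5R)-4-{3-[2,4-bis(methoxymethoxy)phenyl]prop-2-yn-1-yl}-5-(but-3-en-1-yl)-2,2,5-trimethyl-1,3-dioxolane | C=CCC[C@@]1(C)OC(C)(C)O[C@H]1CC#Cc2ccc(OCOC)cc2OCOC | intermediate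
13 | 2,4,6-trihydroxybenzaldehyde | O=Cc1c(O)cc(O)cc1O | starting material
14 | 2,6-dihydroxy-4-(methoxymethoxy)benzaldehyde | O=Cc1c(O)cc(OCOC)cc1O | intermediate
15 | 3-{[(4S,5R)-5-(but-3-en-1-yl)-2,2,5-trimethyl-1,3-dioxolan-4-yl]methyl}-2-[2,4-bis(methoxymethoxy)phenyl]-5-hydroxy-7-(methoxymethoxy)-4H-chromen-4-one | C=CCC[C@@]1(C)OC(C)(C)O[C@H]1Cc2c(-c3ccc(OCOC)cc3OCOC)oc3cc(OCOC)cc(O)c3c2=O | intermediate
16 | allyl bromide (3-bromoprop-1-ene) | C=CCBr | starting material
17 | 3-{[(4S,5R)-5-(but-3-en-1-yl)-2,2,5-trimethyl-1,3-dioxolan-4-yl]methyl}-2-[2,4-bis(methoxymethoxy)phenyl]-7-(methoxymethoxy)-5-(prop-2-en-1-yloxy)-4H-chromen-4-one | C=CCC[C@@]1(C)OC(C)(C)O[C@H]1Cc2c(-c3ccc(OCOC)cc3OCOC)oc3cc(OCOC)cc(OCC=C)c3c2=O | intermediate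
18 | 3-{[(4S,5R)-5-(but-3-en-1-yl)-2,2,5-trimethyl-1,3-dioxolan-4-yl]methyl}-2-[2,4-bis(methoxymethoxy)phenyl]-5-hydroxy-7-(methoxymethoxy)-6-(prop-2-en-1-yl)-4H-chromen-4-one | C=CCC[C@@]1(C)OC(C)(C)O[C@H]1Cc2c(-c3ccc(OCOC)cc3OCOC)oc3cc(OCOC)c(CC=C)c(O)c3c2=O | intermediate
19 | 2-(2,4-dihydroxyphenyl)-3-[(2S,3R)-2,3-dihydroxy-3-methylhept-6-en-1-yl]-5,7-dihydroxy-6-(prop-2-en-1-yl)-4H-chromen-4-one | C=CCC[C@@](C)(O)[C@@H](O)Cc1c(-c2ccc(O)cc2O)oc2cc(O)c(CC=C)c(O)c2c1=O | intermediate
20 | 2-methylbut-2-ene | CC=C(C)C | starting material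
21 | 2-(2,4-dihydroxyphenyl)-3-[(2S,3R)-2,3-dihydroxy-3,7-dimethyloct-6-en-1-yl]-5,7-dihydroxy-6-(3-methylbut-2-en-1-yl)-4H-chromen-4-one (CNP0113932.1) | CC(C)=CCC[C@@](C)(O)[C@@H](O)Cc1c(-c2ccc(O)cc2O)oc2cc(O)c(CC=C(C)C)c(O)c2c1=O | target

**Step count**

Total: 15 steps. Longest linear sequence: 12 steps (1, 2, 3, 4, 5, 8, 9, 11, 12, 13, 14, 15).

**Steps most likely to fail**

Step 11 (rhodium annulation).
- What may go wrong: loss of carbon monoxide from the acyl rhodium intermediate; insertion of the alkyne in the reverse sense; migration of the butenyl double bond by a rhodium hydride; cleavage of the acetals by the acetic acid that is formed.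
- Fallback: ring C is built first and the side chain is attached afterwards. It sets out from 14 and returns to the route at 17.
- Mono-allylation of 14 with 16 (K2CO3, acetone) gives 2-(allyloxy)-6-hydroxy-4-(methoxymethoxy)benzaldehyde F1.
- Addition of the lithium acetylide of 10 (2.2 equiv, THF, −78 °C) gives 1-[2-(allyloxy)-6-hydroxy-4-(methoxymethoxy)phenyl]-3-[2,4-bis(methoxymethoxy)phenyl]prop-2-yn-1-ol F2.
- MnO2 in CH2Cl2 oxidises it to 1-[2-(allyloxy)-6-hydroxy-4-(methoxymethoxy)phenyl]-3-[2,4-bis(methoxymethoxy)phenyl]prop-2-yn-1-one F3.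
- Et2NH in EtOH brings about 6-endo oxa-Michael cyclisation to 5-(allyloxy)-2-[2,4-bis(methoxymethoxy)phenyl]-7-(methoxymethoxy)-4H-chromen-4-one F4.
- Lithiation of F4 at C3 with LiN(i-Pr)2 at −78 °C and BF3·OEt2-promoted opening of epoxide 7 (used as its lithium alkoxide) should give 5-(allyloxy)-2-[2,4-bis(methoxymethoxy)phenyl]-3-[(2S,3R)-2,3-dihydroxy-3-methylhept-6-en-1-yl]-7-(methoxymethoxy)-4H-chromen-4-one F5.
- Acetonide formation as in step 9 converts F5 into 17.

Step 13 (Claisen rearrangement).
- What may go wrong: migration by way of C4a to C8; thermal cyclisation of the new ortho-allyl phenol onto its own double bond; loss of acetals at 195 °C.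
- Fallback: the allyl group is introduced by cross coupling instead of a sigmatropic shift. It sets out from 15 and returns at 18, so steps 12 and 13 fall away.
- Iodination ortho to the chelated hydroxyl (I2, TlOAc, CH2Cl2) should give 3-{[(4S,5R)-5-(but-3-en-1-yl)-2,2,5-trimethyl-1,3-dioxolan-4-yl]methyl}-2-[2,4-bis(methoxymethoxy)phenyl]-5-hydroxy-6-iodo-7-(methoxymethoxy)-4H-chromen-4-one F6.
- Stille coupling of F6 with allyltributylstannane (Pd(PPh3)4, DMF, 90 °C) gives 18.

Step 8 (epoxide opening).
- What may go wrong: quenching of the acetylide by the free tertiary hydroxyl; base-induced epoxide migration (Payne rearrangement) of 7 to the trisubstituted epoxy alcohol; Lewis-acid rearrangement of the epoxide.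
- Fallback: the C1''–alkyne bond is made by SN2 alkylation with the diol already protected. It sets out from tosylate 6, which is then isolated, and returns at 12, so the free epoxy alcohol 7 and step 9 are avoided.
- 2,2-Dimethoxypropane and PPTS convert 6 into [(4S,5R)-5-(but-3-en-1-yl)-2,2,5-trimethyl-1,3-dioxolan-4-yl]methyl 4-methylbenzenesulfonate F7.
- NaI in refluxing acetone gives (4R,5R)-4-(but-3-en-1-yl)-5-(iodomethyl)-2,2,4-trimethyl-1,3-dioxolane F8.
- The lithium acetylide of 10 in THF/DMPU displaces iodide from F8 to give 12.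

**Further compounds**

F1 | step 11 | 2-(allyloxy)-6-hydroxy-4-(methoxymethoxy)benzaldehyde | C=CCOc1cc(OCOC)cc(O)c1C=O
F2 | step 11 | 1-[2-(allyloxy)-6-hydroxy-4-(methoxymethoxy)phenyl]-3-[2,4-bis(methoxymethoxy)phenyl]prop-2-yn-1-ol | C=CCOc1cc(OCOC)cc(O)c1C(O)C#Cc1ccc(OCOC)cc1OCOC
F3 | step 11 | 1-[2-(allyloxy)-6-hydroxy-4-(methoxymethoxy)phenyl]-3-[2,4-bis(methoxymethoxy)phenyl]prop-2-yn-1-one | C=CCOc1cc(OCOC)cc(O)c1C(=O)C#Cc1ccc(OCOC)cc1OCOC
F4 | step 11 | 5-(allyloxy)-2-[2,4-bis(methoxymethoxy)phenyl]-7-(methoxymethoxy)-4H-chromen-4-one | C=CCOc1cc(OCOC)cc2oc(-c3ccc(OCOC)cc3OCOC)cc(=O)c12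
F5 | step 11 | 5-(allyloxy)-2-[2,4-bis(methoxymethoxy)phenyl]-3-[(2S,3R)-2,3-dihydroxy-3-methylhept-6-en-1-yl]-7-(methoxymethoxy)-4H-chromen-4-one | C=CCC[C@@](C)(O)[C@@H](O)Cc1c(-c2ccc(OCOC)cc2OCOC)oc2cc(OCOC)cc(OCC=C)c2c1=O
F6 | step 13 | 3-{[(4S,5R)-5-(but-3-en-1-yl)-2,2,5-trimethyl-1,3-dioxolan-4-yl]methyl}-2-[2,4-bis(methoxymethoxy)phenyl]-5-hydroxy-6-iodo-7-(methoxymethoxy)-4H-chromen-4-one | C=CCC[C@@]1(C)OC(C)(C)O[C@H]1Cc2c(-c3ccc(OCOC)cc3OCOC)oc3cc(OCOC)c(I)c(O)c3c2=O
F7 | step 8 | [(4S,5R)-5-(but-3-en-1-yl)-2,2,5-trimethyl-1,3-dioxolan-4-yl]methyl 4-methylbenzenesulfonate | C=CCC[C@@]1(C)OC(C)(C)O[C@H]1COS(=O)(=O)c2ccc(C)cc2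
F8 | step 8 | (4R,5R)-4-(but-3-en-1-yl)-5-(iodomethyl)-2,2,4-trimethyl-1,3-dioxolane | C=CCC[C@@]1(C)OC(C)(C)O[C@H]1CI
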